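Readings and results are calculated from invented constants, noise included.

Turn percent into millimolar first, then ask what end state free monomer tends towards. Your hunch deserves that check.

| flask | free monomer | initiator | impurity | remark | time |
|---|---|---|---|---|---|
| Sunday's | 10 mM | 1 mM | 0.12 mM | run made earlier |  |
| Wednesday's | 40 mM | 1 mM | 0.12 mM | run made earlier |  |
| flask | 20 mM | 1.0 mM | 0.12 mM |  | 8.0 h |

| run | time / h | monomer in chains / % | free monomer / % |
|---|---|---|---|
| Sunday's | 0.333 | 3.0 | 96.1 |
| Sunday's | 1.00 | 6.0 | 93.8 |
| Sunday's | 2.00 | 6.9 | 93.3 |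
| Sunday's | 3.00 | 5.3 | 94.4 |
| Sunday's | 4.00 | 4.7 | 94.1 |
| Sunday's | 5.00 | 5.1 | 95.8 |
| Sunday's | 6.00 | 4.3 | 96.5 |
| Wednesday's | 1.00 | 6.5 | 93.3 |
| Wednesday's | 2.00 | 12.0 | 88.2 |
| Wednesday's | 3.00 | 16.9 | 84.4 |
| Wednesday's | 4.00 | 21.0 | 80.1 |
| Wednesday's | 5.00 | 24.0 | 76.4 |
| Wednesday's | 6.00 | 27.6 | 72.7 |

(each reading ± 0.5 percentage points)

- the average divides the monomer in chains by the number of chains begun, living and dead together
- the earlier runs do not show the number of chains; that part of a forecast is a guess

- average number of monomer units in a chain (chains begun, living or dead) at 8.0 h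
- part of the free monomer that has reacted at 8.0 h

In Sunday's run, c(free monomer) sinks, turns back and last reads 9.65 mM. Take this reading as the ceiling, the level free monomer tends towards. Call c(free monomer) minus that level the excess. In Wednesday's run the excess falls from 27.7 mM at 1.00 h to 19.4 mM at 6.00 h. That gives 0.0707 h⁻¹, the excess decay constant, a pseudo-first-order constant for the excess.

Assume it holds for this flask, which has the same initiator and impurity charges. The excess starts at 10.3 mM and shrinks to 5.88 mM by 8.0 h. My own figure for c is therefore 22.4%.

Your forecast says 24%, range 17% to 32%, and dp 5.3, range 3.5 to 10, reasoning “so there is a ceiling”. My figure is lower than yours by 1.6 percentage points. The earlier runs show no chain count, so keep your dp as the guess it is.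

The flask gives c 23.1% and dp 5.48. Its living end reads 0.845 mM at 4.00 h and 0.845 mM at 8.00 h. Start from the flask's excess at 4.00 h, 7.41 mM, and apply the constant up to 8.0 h: c comes to 23.8%.

    free monomer + living end → monomer in chains + living end, rate k1*[living end]*[free monomer] (k = 89.0 L mol⁻¹ h⁻¹)
    initiator → spent initiator B (k = 0.130 h⁻¹)
    free monomer + initiator → living end + monomer in chains (k = 160 L mol⁻¹ h⁻¹)
    initiator + impurity → spent initiator A (k = 9.30 × 10⁵ L mol⁻¹ h⁻¹)
    monomer in chains + living end → free monomer + living end, rate k5*[living end] as long as [monomer in chains] is above zero (k = 0.940 h⁻¹)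

Now take the neighbour flask, the same flask with 0.48 mM of impurity and a living end of 0.499 mM at 8.00 h. Scale the constant by the living ends to 0.0418 h⁻¹. The excess then reaches 7.41 mM, so c is 14.7%. The neighbour gives 15.5%.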